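**Retrosynthetic overview**

1. Target 24 comes from alcohol 23 by acetylation; 23 comes from macrolactone 21 by a Schenck ene reaction at the 11Z-alkene and transannular opening of the 7,8-epoxide by the C-11 hydroperoxide (C11–O and C8–O; the 1,2-dioxane is formed last).
2. 21 comes from bromo enal 19 by an electrochemical, chromium-catalysed intramolecular allylation (C1–C2; the 14-membered ring and the α-methylene-γ-lactone form together).
3. 19 comes from epoxy ketone 11 by Horner–Wadsworth–Emmons homologation (C-2, C-3) and Baylis–Hillman/bromide installation (C-15 to C-17).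
4. 11 comes from ketone 7 by chelation-controlled methylation and epoxide closure; 7 comes from acetyl lactone 6 (D-glutamic acid series) and neryl-derived chloride 3 (C9–C10).
5. Ring order: oxirane, then carbocycle plus lactone, then 1,2-dioxane; every stereocentre descends from C-7 of lactone acid 4.

Assumption: 1, 4 and 15 are bought; cembrane numbering (C-1 to C-20, lactone carbonyl C-16, exocyclic methylene C-17) is used for late intermediates and to locate atoms in the "Why" lines. The sense of induction in step 11 is assumed to be (1S,2S); none of the steps has been run.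

**Route**

Step 1
Reactants: 1 neryl chloride, (2Z)-1-chloro-3,7-dimethylocta-2,6-diene
Product: 3 (4Z)-6-chloro-1,1-dimethoxy-4-methylhex-4-ene, via chloro aldehyde 2 (not isolated)
Conditions: O3 (1.0 equiv), CH2Cl2, −78 °C; Me2S; then MeOSiMe3 (2.5 equiv), Me3SiOTf (2 mol %), −78 → −20 °C
Reagents that add atoms: methoxytrimethylsilane, CO[Si](C)(C)C
Why: Ozone attacks only the electron-rich terminal alkene (the 2,3-alkene is deactivated by the allylic chloride) and Noyori acetalisation masks the aldehyde without solvolysing the chloride or touching the Z-alkene (chemoselective ozonolysis, Noyori acetalisation).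

Step 2
Reactants: 4 (R)-5-oxotetrahydrofuran-2-carboxylic acid
Product: 6 (5R)-5-acetyldihydrofuran-2(3H)-one, via acid chloride 5 (not isolated)
Conditions: (COCl)2, DMF (cat.), CH2Cl2, 0 → 20 °C; then MeMgBr (1.05 equiv), Fe(acac)3 (3 mol %), THF, −78 °C
Reagents that add atoms: methylmagnesium bromide, C[Mg]Br
Why: Iron-catalysed acylation of the Grignard reagent by the acid chloride stops at the ketone and tolerates the lactone, and the stereocentre (future C-7) is not touched (Grignard acylation).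

Step 3
Reactants: 6 (5R)-5-acetyldihydrofuran-2(3H)-one; 3 (4Z)-6-chloro-1,1-dimethoxy-4-methylhex-4-ene
Product: 7 (5R)-5-[(4Z)-8,8-dimethoxy-5-methyloct-4-enoyl]dihydrofuran-2(3H)-one
Conditions: LiN(i-Pr)2 (1.05 equiv), THF, −78 °C; then 3, NaI (10 mol %), DMPU, −78 → −30 °C
Reagents that add atoms: none
Why: Kinetic deprotonation occurs at the methyl group, away from the oxygen-bearing α-carbon, and SN2 alkylation by the allylic chloride forms C9–C10 with the Z-alkene retained and C-7 untouched (kinetic enolate alkylation).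

Step 4
Reactants: 7 (5R)-5-[(4Z)-8,8-dimethoxy-5-methyloct-4-enoyl]dihydrofuran-2(3H)-one
Product: 9 (5R,6S,9Z)-5,6-dihydroxy-13,13-dimethoxy-6,10-dimethyltridec-9-en-2-one, via Weinreb amide 8 (not isolated)
Conditions: MeNH(OMe)·HCl (1.3 equiv), i-PrMgCl (2.6 equiv), THF, −20 °C; then MeMgBr (4 equiv), −78 → −10 °C; aq. NH4Cl
Reagents that add atoms: methylmagnesium bromide, C[Mg]Br
Why: The magnesium amide opens the lactone to the Weinreb amide and leaves a magnesium alkoxide at C-7, so MeMgBr adds to the α-alkoxido ketone through the Cram cyclic (chelate) model from the face of the C-7 hydrogen, setting C-8 (6S in the name) from 7R, while the Weinreb amide stops at the methyl ketone (chelation-controlled Grignard addition, Weinreb ketone synthesis).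

Step 5
Reactants: 9 (5R,6S,9Z)-5,6-dihydroxy-13,13-dimethoxy-6,10-dimethyltridec-9-en-2-one
Product: 11 4-{(2S,3S)-3-[(3Z)-7,7-dimethoxy-4-methylhept-3-en-1-yl]-3-methyloxiran-2-yl}butan-2-one, via mesylate 10 (not isolated)
Conditions: MsCl (1.1 equiv), Et3N, CH2Cl2, −20 °C; then K2CO3, MeOH, 0 → 20 °C
Reagents that add atoms: none
Why: Only the secondary C-7 hydroxyl is sulfonylated and the tertiary alkoxide displaces the mesylate with inversion at C-7, giving the trans (7S,8S) trisubstituted epoxide stereospecifically (intramolecular SN2 epoxide closure).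

Step 6
Reactants: 11 4-{(2S,3S)-3-[(3Z)-7,7-dimethoxy-4-methylhept-3-en-1-yl]-3-methyloxiran-2-yl}butan-2-one
Product: 12 methyl (2E)-5-{(2S,3S)-3-[(3Z)-7,7-dimethoxy-4-methylhept-3-en-1-yl]-3-methyloxiran-2-yl}-3-methylpent-2-enoate
Conditions: (MeO)2P(O)CH2CO2Me, NaH, THF, 0 → 45 °C; 2Z isomer (expected about 1 part in 5) removed by chromatography
Reagents that add atoms: trimethyl phosphonoacetate, COC(=O)CP(=O)(OC)OC
Why: Horner–Wadsworth–Emmons olefination of the methyl ketone gives mainly the E-enoate, a configurationally stable carrier of the future 3E-alkene, and the epoxide and acetal are inert to the phosphonate anion.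

Step 7
Reactants: 12 methyl (2E)-5-{(2S,3S)-3-[(3Z)-7,7-dimethoxy-4-methylhept-3-en-1-yl]-3-methyloxiran-2-yl}-3-methylpent-2-enoate
Product: 14 (4Z)-7-{(2S,3S)-3-[(3E)-5-hydroxy-3-methylpent-3-en-1-yl]-2-methyloxiran-2-yl}-4-methylhept-4-enal, via allylic alcohol 13 (not isolated)
Conditions: i-Bu2AlH (2.3 equiv), CH2Cl2, −78 °C; aq. KNaC4H4O6; then PPTS (10 mol %), acetone–H2O 9:1, 20 °C
Reagents that add atoms: water, O
Why: i-Bu2AlH at −78 °C reduces the conjugated ester to the allylic alcohol without opening the trisubstituted epoxide, and mild PPTS hydrolysis then unmasks the dimethyl acetal (ester reduction, acetal hydrolysis).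

Step 8
Reactants: 14 (4Z)-7-{(2S,3S)-3-[(3E)-5-hydroxy-3-methylpent-3-en-1-yl]-2-methyloxiran-2-yl}-4-methylhept-4-enal; 15 methyl acrylate
Product: 16 methyl (3RS,6Z)-3-hydroxy-9-{(2S,3S)-3-[(3E)-5-hydroxy-3-methylpent-3-en-1-yl]-2-methyloxiran-2-yl}-6-methyl-2-methylidenenon-6-enoate
Conditions: 15 (6 equiv), DABCO (1 equiv), MeOH (2 equiv), 20 °C, 5 d
Reagents that add atoms: none
Why: The DABCO–acrylate zwitterion adds to the unhindered aliphatic aldehyde (Morita–Baylis–Hillman reaction); the new carbinol centre forms as both epimers, which is irrelevant because it becomes sp2 in step 10.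

Step 9
Reactants: 16 methyl (3RS,6Z)-3-hydroxy-9-{(2S,3S)-3-[(3E)-5-hydroxy-3-methylpent-3-en-1-yl]-2-methyloxiran-2-yl}-6-methyl-2-methylidenenon-6-enoate
Product: 17 methyl (3RS,6Z)-3-hydroxy-6-methyl-9-{(2S,3S)-2-methyl-3-[(3E)-3-methyl-5-oxopent-3-en-1-yl]oxiran-2-yl}-2-methylidenenon-6-enoate
Conditions: TEMPO (10 mol %), PhI(OAc)2 (1.1 equiv), CH2Cl2, 20 °C
Reagents that add atoms: none
Why: The oxoammonium salt oxidises the primary allylic alcohol much faster than the secondary Baylis–Hillman alcohol and stops at the enal, and the enal is made only after the amine-mediated step so that its 2E geometry is not scrambled (TEMPO/PhI(OAc)2 oxidation).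

Step 10
Reactants: 17 methyl (3RS,6Z)-3-hydroxy-6-methyl-9-{(2S,3S)-2-methyl-3-[(3E)-3-methyl-5-oxopent-3-en-1-yl]oxiran-2-yl}-2-methylidenenon-6-enoate
Product: 19 methyl (2Z,6Z)-2-(bromomethyl)-6-methyl-9-{(2S,3S)-2-methyl-3-[(3E)-3-methyl-5-oxopent-3-en-1-yl]oxiran-2-yl}nona-2,6-dienoate, via mesylate 18 (not isolated)
Conditions: MsCl, Et3N, CH2Cl2, −40 °C; then LiBr (3 equiv), THF, −20 → 0 °C; used at once
Reagents that add atoms: lithium bromide, [Li+].[Br-]
Why: The Baylis–Hillman mesylate is displaced by bromide in the SN2′ sense to the thermodynamically preferred (2Z)-2-(bromomethyl)enoate, with the alkyl chain trans to the ester (allylic transposition).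

Step 11
Reactants: 19 methyl (2Z,6Z)-2-(bromomethyl)-6-methyl-9-{(2S,3S)-2-methyl-3-[(3E)-3-methyl-5-oxopent-3-en-1-yl]oxiran-2-yl}nona-2,6-dienoate
Product: 21 (1S,2S,3E,7S,8S,11Z)-7,8-epoxycembra-3,11,15(17)-trien-16,2-olide, via silyl ether 20 (not isolated)
Conditions: CrCl3 (15 mol %), Me3SiCl (2.5 equiv), LiCl (0.2 M), DMF–THF 1:1, undivided cell, reticulated vitreous carbon cathode, sacrificial zinc anode, constant current (about 2.3 F per mol), 19 added by syringe pump over 10 h (final 2 mM), 20 °C; aq. citric acid; then PPTS (5 mol %), CH2Cl2, 20 °C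
Reagents that add atoms: none
Why: Proposed new method: cathodic reduction of trivalent to divalent chromium lets the metal insert into the allylic C–Br bond to give a (Z)-2-(methoxycarbonyl)allylchromium species that adds through its γ-carbon (C-1) to the tethered enal in a closed chair transition state (syn adduct, hence the cis-lactone after lactonisation), Me3SiCl cleaves the Cr–O bond so that chromium turns over at the cathode, and the rigid trans 7S,8S-epoxide in the folded chain is expected to relay the absolute sense to C-1 and C-2 by macrocyclic stereocontrol; the closest known chemistry is the stoichiometric CrCl2 Nozaki–Hiyama–Kishi allylation giving α-methylene-γ-butyrolactones and the electrochemically driven chromium-catalysed Nozaki–Hiyama–Kishi coupling, neither shown for macrocyclisation of a 2-(bromomethyl)enoate.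

Step 12
Reactants: 21 (1S,2S,3E,7S,8S,11Z)-7,8-epoxycembra-3,11,15(17)-trien-16,2-olide
Product: 23 (1S,2S,3E,7S,8R,11S,12E)-8,11-epidioxy-7-hydroxycembra-3,12,15(17)-trien-16,2-olide, via hydroperoxide 22 (not isolated)
Conditions: O2, tetraphenylporphyrin (1 mol %), CH2Cl2, white LED, −30 °C; then TsOH·H2O (5 mol %), −30 → 0 °C
Reagents that add atoms: dioxygen, O=O
Why: Sensitised singlet oxygen reacts at the electron-rich 11Z-alkene by the Schenck ene reaction, the cis effect allowing hydrogen abstraction from C-13 so that oxygen goes to C-11 and the new 12,13-alkene is E, and acid then lets the C-11 hydroperoxide open the epoxide at the tertiary C-8 by transannular 6-exo SN2 attack with inversion (8R), which only the 11S hydroperoxide can do because the ten-carbon loop spans the 1,2-dioxane only in the cis sense, so C-8 and C-11 are both fixed by the epoxide.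

Step 13
Reactants: 23 (1S,2S,3E,7S,8R,11S,12E)-8,11-epidioxy-7-hydroxycembra-3,12,15(17)-trien-16,2-olide
Product: 24 (1S,2S,3E,7S,8R,11S,12E)-7-acetoxy-8,11-epidioxycembra-3,12,15(17)-trien-16,2-olide
Conditions: Ac2O (3 equiv), pyridine, DMAP (5 mol %), CH2Cl2, 0 °C
Reagents that add atoms: acetic anhydride, CC(=O)OC(C)=O
Why: DMAP-catalysed acetylation of the secondary C-7 alcohol touches no stereocentre, and pyridine is too weak a base to trigger Kornblum–DeLaMare fragmentation of the peroxide.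

**Compound list**

1 | neryl chloride, (2Z)-1-chloro-3,7-dimethylocta-2,6-diene | CC(C)=CCC/C(C)=C\CCl | starting material
2 | (4Z)-6-chloro-4-methylhex-4-enal | O=CCC/C(C)=C\CCl | intermediate
3 | (4Z)-6-chloro-1,1-dimethoxy-4-methylhex-4-ene | COC(OC)CC/C(C)=C\CCl | intermediate
4 | (R)-5-oxotetrahydrofuran-2-carboxylic acid | O=C(O)[C@H]1CCC(=O)O1 | starting material
5 | (R)-5-oxotetrahydrofuran-2-carbonyl chloride | O=C(Cl)[C@H]1CCC(=O)O1 | intermediate
6 | (5R)-5-acetyldihydrofuran-2(3H)-one | CC(=O)[C@H]1CCC(=O)O1 | intermediate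
7 | (5R)-5-[(4Z)-8,8-dimethoxy-5-methyloct-4-enoyl]dihydrofuran-2(3H)-one | COC(OC)CC/C(C)=C\CCC(=O)[C@H]1CCC(=O)O1 | intermediate
8 | (4R,8Z)-4-hydroxy-N,12,12-trimethoxy-N,9-dimethyl-5-oxododec-8-enamide | CON(C)C(=O)CC[C@@H](O)C(=O)CC/C=C(C)\CCC(OC)OC | intermediate
9 | (5R,6S,9Z)-5,6-dihydroxy-13,13-dimethoxy-6,10-dimethyltridec-9-en-2-one | CC(=O)CC[C@@H](O)[C@@](C)(O)CC/C=C(C)\CCC(OC)OC | intermediate
10 | (5R,6S,9Z)-6-hydroxy-13,13-dimethoxy-6,10-dimethyl-2-oxotridec-9-en-5-yl methanesulfonate | CC(=O)CC[C@@H](OS(C)(=O)=O)[C@@](C)(O)CC/C=C(C)\CCC(OC)OC | intermediate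
11 | 4-{(2S,3S)-3-[(3Z)-7,7-dimethoxy-4-methylhept-3-en-1-yl]-3-methyloxiran-2-yl}butan-2-one | CC(=O)CC[C@@H]1O[C@@]1(C)CC/C=C(C)\CCC(OC)OC | intermediate
12 | methyl (2E)-5-{(2S,3S)-3-[(3Z)-7,7-dimethoxy-4-methylhept-3-en-1-yl]-3-methyloxiran-2-yl}-3-methylpent-2-enoate | COC(=O)/C=C(\C)CC[C@@H]1O[C@@]1(C)CC/C=C(C)\CCC(OC)OC | intermediate
13 | (2E)-5-{(2S,3S)-3-[(3Z)-7,7-dimethoxy-4-methylhept-3-en-1-yl]-3-methyloxiran-2-yl}-3-methylpent-2-en-1-ol | OC/C=C(\C)CC[C@@H]1O[C@@]1(C)CC/C=C(C)\CCC(OC)OC | intermediate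
14 | (4Z)-7-{(2S,3S)-3-[(3E)-5-hydroxy-3-methylpent-3-en-1-yl]-2-methyloxiran-2-yl}-4-methylhept-4-enal | OC/C=C(\C)CC[C@@H]1O[C@@]1(C)CC/C=C(C)\CCC=O | intermediate
15 | methyl acrylate | C=CC(=O)OC | starting material
16 | methyl (3RS,6Z)-3-hydroxy-9-{(2S,3S)-3-[(3E)-5-hydroxy-3-methylpent-3-en-1-yl]-2-methyloxiran-2-yl}-6-methyl-2-methylidenenon-6-enoate | OC/C=C(\C)CC[C@@H]1O[C@@]1(C)CC/C=C(C)\CCC(O)C(=C)C(=O)OC | intermediate
17 | methyl (3RS,6Z)-3-hydroxy-6-methyl-9-{(2S,3S)-2-methyl-3-[(3E)-3-methyl-5-oxopent-3-en-1-yl]oxiran-2-yl}-2-methylidenenon-6-enoate | O=C/C=C(\C)CC[C@@H]1O[C@@]1(C)CC/C=C(C)\CCC(O)C(=C)C(=O)OC | intermediate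
18 | 3-O-methanesulfonate of 17 | O=C/C=C(\C)CC[C@@H]1O[C@@]1(C)CC/C=C(C)\CCC(OS(C)(=O)=O)C(=C)C(=O)OC | intermediate
19 | methyl (2Z,6Z)-2-(bromomethyl)-6-methyl-9-{(2S,3S)-2-methyl-3-[(3E)-3-methyl-5-oxopent-3-en-1-yl]oxiran-2-yl}nona-2,6-dienoate | O=C/C=C(\C)CC[C@@H]1O[C@@]1(C)CC/C=C(C)\CC/C=C(\CBr)C(=O)OC | intermediate
20 | methyl (1S,2S,3E,7S,8S,11Z)-7,8-epoxy-2-(trimethylsilyloxy)cembra-3,11,15(17)-trien-16-oate | C=C(C(=O)OC)[C@H]1[C@@H](O[Si](C)(C)C)/C=C(\C)CC[C@@H]2O[C@@]2(C)CC/C=C(C)\CC1 | intermediate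
21 | (1S,2S,3E,7S,8S,11Z)-7,8-epoxycembra-3,11,15(17)-trien-16,2-olide (cis-fused α-methylene-γ-lactone) | C=C1C(=O)O[C@H]2/C=C(\C)CC[C@@H]3O[C@@]3(C)CC/C=C(C)\CC[C@@H]12 | intermediate
22 | (1S,2S,3E,7S,8S,11S,12E)-7,8-epoxy-11-hydroperoxycembra-3,12,15(17)-trien-16,2-olide | C=C1C(=O)O[C@H]2/C=C(\C)CC[C@@H]3O[C@@]3(C)CC[C@H](OO)/C(C)=C/C[C@@H]12 | intermediate
23 | (1S,2S,3E,7S,8R,11S,12E)-8,11-epidioxy-7-hydroxycembra-3,12,15(17)-trien-16,2-olide | C=C1C(=O)O[C@H]2/C=C(\C)CC[C@H](O)[C@@]3(C)CC[C@H](OO3)/C(C)=C/C[C@@H]12 | intermediate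
24 | (1S,2S,3E,7S,8R,11S,12E)-7-acetoxy-8,11-epidioxycembra-3,12,15(17)-trien-16,2-olide | C=C1C(=O)O[C@H]2/C=C(\C)CC[C@H](OC(C)=O)[C@@]3(C)CC[C@H](OO3)/C(C)=C/C[C@@H]12 | target

**Step count and risks**

Total step count: 13. Longest linear sequence: 12 steps (4 to 24, steps 2–13); step 1 is a one-step side branch.

Step 11 (the new step) is the most likely to fail. The electrochemical chromium turnover has not been shown for a macrocyclising 2-(bromomethyl)enoate, the epoxide may not survive the Lewis-acidic medium, and the relay of configuration from the epoxide to C-1 and C-2 is only an expectation. The fallback uses known chemistry and a different activation mode. It sets out from 17, which is acetylated (Ac2O, pyridine) to methyl (3RS,6Z)-3-acetoxy-6-methyl-9-{(2S,3S)-2-methyl-3-[(3E)-3-methyl-5-oxopent-3-en-1-yl]oxiran-2-yl}-2-methylidenenon-6-enoate F1. Under Pd(PPh3)4 (zerovalent palladium, 5 mol %) and indium monoiodide InI in THF at high dilution, F1 is ionised to the π-allyl complex, transmetalated to the allylindium species and added to the enal. This gives methyl (1S,2S,3E,7S,8S,11Z)-7,8-epoxy-2-hydroxycembra-3,11,15(17)-trien-16-oate F2, which lactonises with PPTS and comes back to the route at 21.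

Step 12 is the second risk. The ene reaction can also abstract hydrogen from C-10 (giving the 12-hydroperoxide), so at most about half of the material is usable, and only the 11S hydroperoxide cyclises. The fallback sets out from 21 and forms the two C–O bonds in the opposite order. Perhydrolysis with anhydrous ethereal H2O2 and H3PMo12O40 (cat.) opens the epoxide at C-8 with inversion to (1S,2S,3E,7S,8R,11Z)-8-hydroperoxy-7-hydroxycembra-3,11,15(17)-trien-16,2-olide F3. N-Iodosuccinimide in CH2Cl2 at −40 °C then closes the 1,2-dioxane by transannular iodoperoxidation at C-11, giving (1S,2S,3E,7S,8R,11S)-8,11-epidioxy-7-hydroxy-12-iodocembra-3,15(17)-dien-16,2-olide F4. AgOTf with 2,6-di-tert-butylpyridine removes HI to the 12E-alkene (the 12(20)-exo isomer is separated), coming back to the route at 23.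

Step 3 is the third risk. The lithium enolate of an α-acyloxy methyl ketone may equilibrate (epimerising C-7) or be alkylated twice. The fallback sets out from 6, which is condensed with 1,1-dimethylhydrazine to (5R)-5-[1-(2,2-dimethylhydrazinylidene)ethyl]dihydrofuran-2(3H)-one F5. Its azaenolate (LiN(i-Pr)2, THF, −78 °C) is alkylated with 3 at the methyl carbon to (5R)-5-[(4Z)-1-(2,2-dimethylhydrazinylidene)-8,8-dimethoxy-5-methyloct-4-en-1-yl]dihydrofuran-2(3H)-one F6. Hydrolysis with CuCl2 in THF–pH 7 buffer comes back to the route at 7.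

**Further compounds**

F1 | step 11 | methyl (3RS,6Z)-3-acetoxy-6-methyl-9-{(2S,3S)-2-methyl-3-[(3E)-3-methyl-5-oxopent-3-en-1-yl]oxiran-2-yl}-2-methylidenenon-6-enoate | O=C/C=C(\C)CC[C@@H]1O[C@@]1(C)CC/C=C(C)\CCC(OC(C)=O)C(=C)C(=O)OC
F2 | step 11 | methyl (1S,2S,3E,7S,8S,11Z)-7,8-epoxy-2-hydroxycembra-3,11,15(17)-trien-16-oate | C=C(C(=O)OC)[C@H]1[C@@H](O)/C=C(\C)CC[C@@H]2O[C@@]2(C)CC/C=C(C)\CC1
F3 | step 12 | (1S,2S,3E,7S,8R,11Z)-8-hydroperoxy-7-hydroxycembra-3,11,15(17)-trien-16,2-olide | C=C1C(=O)O[C@H]2/C=C(\C)CC[C@H](O)[C@](C)(OO)CC/C=C(C)\CC[C@@H]12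
F4 | step 12 | (1S,2S,3E,7S,8R,11S)-8,11-epidioxy-7-hydroxy-12-iodocembra-3,15(17)-dien-16,2-olide | C=C1C(=O)O[C@H]2/C=C(\C)CC[C@H](O)[C@@]3(C)CC[C@H](OO3)C(C)(I)CC[C@@H]12
F5 | step 3 | (5R)-5-[1-(2,2-dimethylhydrazinylidene)ethyl]dihydrofuran-2(3H)-one | CN(C)N=C(C)[C@H]1CCC(=O)O1
F6 | step 3 | (5R)-5-[(4Z)-1-(2,2-dimethylhydrazinylidene)-8,8-dimethoxy-5-methyloct-4-en-1-yl]dihydrofuran-2(3H)-one | CN(C)N=C(CC/C=C(C)\CCC(OC)OC)[C@H]1CCC(=O)O1
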